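**Assumption (one line):** (E)-3-methylpent-2-en-4-yn-1-ol (3) and 5-iodo-2-methylpent-2-ene (7) are taken as catalogue items; the ligand enantiomer in Step 4 is assigned by analogy with the cyclohexenone case and would be confirmed on the first adduct.

## Retrosynthetic overview

1. The target (18) ⇐ epoxy aldehyde 17 by Wharton transposition (the carbinol comes from a Sharpless epoxide); the bromochloride ⇐ (R)-epoxide 12 by bromide opening with inversion, then bromonium-assisted chlorination.
2. 7-Oxanorbornane 11 ⇐ cis-4-methylidenecyclohexanol 10 by transannular Markovnikov alkoxymercuration, which forms the C1–O bridge and the C1 methyl together. The carbocycle comes from the arene; the oxa-bridge is the second ring formed.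
3. 10 ⇐ enone 8 (reduction, ketal hydrolysis, methylenation); the quaternary C3 ⇐ α′-methylation then homoprenylation of enone 6.
4. 6 ⇐ enantioselective, desymmetrising Cu-catalysed conjugate addition of a functionalised dialkylzinc (from diene 5) to the achiral dienone 2 ⇐ oxidative dearomatisation of 4-methoxyphenol (1).

## Route

**Step 1**
Reactants: 1, 4-methoxyphenol
Product: 2, 4,4-dimethoxycyclohexa-2,5-dien-1-one
Conditions: PhI(OAc)2, MeOH, 0 °C → rt
Reagents that add atoms: methanol, CO
Why: Hypervalent-iodine oxidative dearomatisation (quinone monoketal synthesis): the phenoxenium ion is trapped at C4 by MeOH to give an achiral cross-conjugated dienone with two homotopic enone units; no stereocentre is formed.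

**Step 2**
Reactants: 3, (E)-3-methylpent-2-en-4-yn-1-ol
Product: 4, (E)-tert-butyl[(3-methylpent-2-en-4-yn-1-yl)oxy]diphenylsilane
Conditions: TBDPSCl, imidazole, CH2Cl2, rt
Reagents that add atoms: tert-butyl(chloro)diphenylsilane, CC(C)(C)[Si](Cl)(c1ccccc1)c1ccccc1
Why: Standard silylation of the primary allylic alcohol; the (E)-trisubstituted olefin is untouched.

**Step 3**
Reactants: 4, enyne silyl ether
Product: 5, (E)-tert-butyl[(3-methylpenta-2,4-dien-1-yl)oxy]diphenylsilane
Conditions: H2 (1 atm), Lindlar catalyst, quinoline, hexane, rt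
Reagents that add atoms: none
Why: Lindlar semihydrogenation of the terminal alkyne stops at the vinyl group and leaves the (E)-trisubstituted alkene intact.

**Step 4 (key step)**
Reactants: 2, 4,4-dimethoxycyclohexa-2,5-dien-1-one; 5, dienyl silyl ether
Product: 6, (S)-5-[(E)-5-(tert-butyldiphenylsilyloxy)-3-methylpent-3-en-1-yl]-4,4-dimethoxycyclohex-2-en-1-one
Conditions: 5, Et2BH, Et2O, 0 °C; Et2Zn, 0 °C, then vacuum; then 2, Cu(OTf)2 (2 mol %), (R,S,S)-L* (4 mol %), toluene, −25 °C; aq NH4Cl. L* = O,O′-(R)-1,1′-binaphthyl-2,2′-diyl N,N-bis[(S)-1-phenylethyl]phosphoramidite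
Reagents that add atoms: none (the C6 chain comes from reactant 5)
Why: Knochel hydroboration/boron–zinc exchange (boron adds to the terminal vinyl carbon) gives the primary dialkylzinc, and Feringa-type Cu–phosphoramidite asymmetric conjugate addition then desymmetrises the achiral dienone, the catalyst choosing one enone face so that C5 is set as (S) (this substrate class gives ≥97% ee with Et2Zn); only mono-addition occurs at −25 °C.

**Step 5**
Reactants: 6, enone; 7, 5-iodo-2-methylpent-2-ene
Product: 8, (5S,6S)-5-[(E)-5-(tert-butyldiphenylsilyloxy)-3-methylpent-3-en-1-yl]-4,4-dimethoxy-6-methyl-6-(4-methylpent-3-en-1-yl)cyclohex-2-en-1-one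
Conditions: LDA, THF, −78 °C, then MeI (1.0 equiv), −78 → −20 °C; then LDA, DMPU, 7, −78 → 0 °C (one pot)
Reagents that add atoms: iodomethane, CI
Why: Two successive kinetic α′-enolate alkylations (C6 is the only enolisable position, and once quaternary it blocks aromatisation); in the second, A(1,2) strain puts the C5 chain pseudoaxial, so the homoprenyl iodide enters anti to it and the C6 methyl ends up cis to the C5 chain.

**Step 6**
Reactants: 8, enone ketal
Product: 9, (2S,3S,4S)-2-[(E)-5-(tert-butyldiphenylsilyloxy)-3-methylpent-3-en-1-yl]-4-hydroxy-3-methyl-3-(4-methylpent-3-en-1-yl)cyclohexan-1-one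
Conditions: NiCl2·6H2O, NaBH4, MeOH, −20 → 0 °C; then 1 M HCl, THF, rt
Reagents that add atoms: water, O
Why: Nickel boride conjugate reduction of the disubstituted enone C=C (trisubstituted olefins are inert) followed by borohydride reduction, with hydride delivered axially anti to the axial α-methyl so that the equatorial alcohol is cis to that methyl and to the C2 chain; the acidic work-up hydrolyses the dimethyl ketal, which had masked the second carbonyl during reduction.

**Step 7**
Reactants: 9, γ-hydroxy ketone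
Product: 10, (1S,2S,3R)-3-[(E)-5-(tert-butyldiphenylsilyloxy)-3-methylpent-3-en-1-yl]-2-methyl-4-methylidene-2-(4-methylpent-3-en-1-yl)cyclohexan-1-ol
Conditions: Ph3PCH3Br, KOt-Bu (3 equiv ylide), THF, 0 °C → rt
Reagents that add atoms: methyltriphenylphosphonium bromide, C[P+](c1ccccc1)(c1ccccc1)c1ccccc1.[Br-]
Why: Wittig methylenation with excess ylide tolerates the free alkoxide, and the α-stereocentre already has its thermodynamically preferred trans-diequatorial arrangement, so it is not at risk from enolisation.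

**Step 8**
Reactants: 10, cis-4-methylidenecyclohexanol
Product: 11, tert-butyl{[(E)-5-[(1R,2S,3S,4S)-1,3-dimethyl-3-(4-methylpent-3-en-1-yl)-7-oxabicyclo[2.2.1]heptan-2-yl]-3-methylpent-2-en-1-yl]oxy}diphenylsilane
Conditions: Hg(OCOCF3)2, CH2Cl2, −20 °C; then NaBH4, aq NaOH
Reagents that add atoms: none
Why: Intramolecular Markovnikov alkoxymercuration–demercuration (as in terpinen-4-ol → 1,4-cineole): the hydroxyl attacks the tertiary carbon through a boat with no free cation, so the bridge forms on the hydroxyl face and fixes the bridgehead C1 with the C2 chain and C3 methyl exo; the side-chain olefins have no nucleophile within reach of a 5- or 6-membered Markovnikov closure.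

**Step 9**
Reactants: 11, oxanorbornane diene
Product: 12, the C3 side chain is now 2-[(R)-3,3-dimethyloxiran-2-yl]ethyl (rest as 11)
Conditions: D-fructose-derived Shi ketone (0.3 equiv), Oxone, K2CO3, Bu4NHSO4, MeCN–DMM–buffer (pH 10.5), 0 °C
Reagents that add atoms: Oxone (KHSO5), OOS(=O)(=O)[O-].[K+]
Why: Shi asymmetric epoxidation is reagent-controlled and gives the (R)-epoxide of the R–CH=CMe2 terminus; the electron-rich prenyl-type olefin reacts faster than the olefin deactivated and shielded by the allylic OTBDPS group (as in farnesyl derivatives).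

**Step 10**
Reactants: 12, epoxide
Product: 13, the C3 side chain is now (S)-3-bromo-4-hydroxy-4-methylpentyl
Conditions: Li2NiBr4, THF, 0 °C → rt
Reagents that add atoms: dilithium tetrabromonickelate, [Li+].[Li+].Br[Ni-2](Br)(Br)Br
Why: SN2 opening of the trisubstituted epoxide by bromide at the less substituted carbon with inversion gives the (S)-secondary bromide and a tertiary alcohol.

**Step 11**
Reactants: 13, bromohydrin
Product: 14, the C3 side chain is now (S)-3-bromo-4-chloro-4-methylpentyl (TBDPS ether)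
Conditions: SOCl2, 2,6-di-tert-butylpyridine, CH2Cl2, −20 → 0 °C
Reagents that add atoms: thionyl chloride, O=S(Cl)Cl
Why: The tertiary chlorosulfite ionises with anchimeric assistance from the neighbouring bromine (bromonium ion, Winstein–Lucas retention) and chloride opens it at the tertiary carbon, so the C–Br stereocentre is kept and the regiochemistry is that of a Markovnikov bromochlorination.

**Step 12**
Reactants: 14, silyl ether
Product: 15, (E)-5-[(1R,2S,3S,4S)-3-((S)-3-bromo-4-chloro-4-methylpentyl)-1,3-dimethyl-7-oxabicyclo[2.2.1]heptan-2-yl]-3-methylpent-2-en-1-ol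
Conditions: HF·pyridine, THF–pyridine, 0 °C
Reagents that add atoms: none
Why: Buffered fluoride desilylation is non-basic and non-reducing, so the vicinal bromochloride survives.

**Step 13**
Reactants: 15, allylic alcohol
Product: 16, [(2S,3S)-3-methyl-3-{2-[(1R,2S,3S,4S)-3-((S)-3-bromo-4-chloro-4-methylpentyl)-1,3-dimethyl-7-oxabicyclo[2.2.1]heptan-2-yl]ethyl}oxiran-2-yl]methanol
Conditions: Ti(Oi-Pr)4 (10 mol %), L-(+)-DET (12 mol %), t-BuOOH, 4 Å MS, CH2Cl2, −20 °C
Reagents that add atoms: tert-butyl hydroperoxide, CC(C)(C)OO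
Why: Sharpless asymmetric epoxidation of the geraniol-type (E)-allylic alcohol with L-(+)-DET gives the (2S,3S)-epoxide under reagent control, setting the future carbinol carbon as (S).

**Step 14**
Reactants: 16, epoxy alcohol
Product: 17, the corresponding (2R,3S)-epoxy aldehyde (oxirane-2-carbaldehyde)
Conditions: Dess–Martin periodinane, NaHCO3, CH2Cl2, 0 °C
Reagents that add atoms: none
Why: Buffered Dess–Martin oxidation gives the α,β-epoxy aldehyde without epimerisation or epoxide opening (the CIP label at C2 changes, the geometry does not).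

**Step 15**
Reactants: 17, epoxy aldehyde
Product: 18, (S)-5-[(1R,2S,3S,4S)-3-((S)-3-bromo-4-chloro-4-methylpentyl)-1,3-dimethyl-7-oxabicyclo[2.2.1]heptan-2-yl]-3-methylpent-1-en-3-ol
Conditions: N2H4·H2O, AcOH (cat.), MeOH, 0 °C
Reagents that add atoms: none
Why: Wharton transposition: the epoxy hydrazone fragments with loss of N2, cleaving only the C2–O bond, so the (3S) C–O bond becomes the (S)-tertiary allylic alcohol and C1–C2 becomes the vinyl group under conditions the bromochloride tolerates.

## Compound list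

1 | 4-methoxyphenol | COc1ccc(O)cc1 | starting material
2 | 4,4-dimethoxycyclohexa-2,5-dien-1-one | COC1(OC)C=CC(=O)C=C1 | intermediate
3 | (E)-3-methylpent-2-en-4-yn-1-ol | C#C/C(C)=C/CO | starting material
4 | (E)-tert-butyl[(3-methylpent-2-en-4-yn-1-yl)oxy]diphenylsilane | C#C/C(C)=C/CO[Si](c1ccccc1)(c1ccccc1)C(C)(C)C | intermediate
5 | (E)-tert-butyl[(3-methylpenta-2,4-dien-1-yl)oxy]diphenylsilane | C=C/C(C)=C/CO[Si](c1ccccc1)(c1ccccc1)C(C)(C)C | intermediate
6 | (S)-5-[(E)-5-(TBDPSO)-3-methylpent-3-en-1-yl]-4,4-dimethoxycyclohex-2-en-1-one | CC(C)(C)[Si](c1ccccc1)(c1ccccc1)OC/C=C(\C)CC[C@H]1CC(=O)C=CC1(OC)OC | intermediate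
7 | 5-iodo-2-methylpent-2-ene | CC(C)=CCCI | starting material
8 | (5S,6S)-5-[(E)-5-(TBDPSO)-3-methylpent-3-en-1-yl]-4,4-dimethoxy-6-methyl-6-(4-methylpent-3-en-1-yl)cyclohex-2-en-1-one | CC(C)(C)[Si](c1ccccc1)(c1ccccc1)OC/C=C(\C)CC[C@H]1[C@](C)(CCC=C(C)C)C(=O)C=CC1(OC)OC | intermediate
9 | (2S,3S,4S)-2-[(E)-5-(TBDPSO)-3-methylpent-3-en-1-yl]-4-hydroxy-3-methyl-3-(4-methylpent-3-en-1-yl)cyclohexan-1-one | CC(C)(C)[Si](c1ccccc1)(c1ccccc1)OC/C=C(\C)CC[C@H]1[C@](C)(CCC=C(C)C)[C@@H](O)CCC1=O | intermediate
10 | (1S,2S,3R)-3-[(E)-5-(TBDPSO)-3-methylpent-3-en-1-yl]-2-methyl-4-methylidene-2-(4-methylpent-3-en-1-yl)cyclohexan-1-ol | CC(C)(C)[Si](c1ccccc1)(c1ccccc1)OC/C=C(\C)CC[C@H]1[C@](C)(CCC=C(C)C)[C@@H](O)CCC1=C | intermediate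
11 | (1R,2S,3S,4S)-2-[(E)-5-(TBDPSO)-3-methylpent-3-en-1-yl]-1,3-dimethyl-3-(4-methylpent-3-en-1-yl)-7-oxabicyclo[2.2.1]heptane | CC(C)(C)[Si](c1ccccc1)(c1ccccc1)OC/C=C(\C)CC[C@H]1[C@](C)(CCC=C(C)C)[C@@H]2CC[C@@]1(C)O2 | intermediate
12 | as 11, with 3-{2-[(R)-3,3-dimethyloxiran-2-yl]ethyl} | CC(C)(C)[Si](c1ccccc1)(c1ccccc1)OC/C=C(\C)CC[C@H]1[C@](C)(CC[C@H]3OC3(C)C)[C@@H]2CC[C@@]1(C)O2 | intermediate
13 | as 11, with 3-[(S)-3-bromo-4-hydroxy-4-methylpentyl] | CC(C)(C)[Si](c1ccccc1)(c1ccccc1)OC/C=C(\C)CC[C@H]1[C@](C)(CC[C@H](Br)C(C)(C)O)[C@@H]2CC[C@@]1(C)O2 | intermediate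
14 | as 11, with 3-[(S)-3-bromo-4-chloro-4-methylpentyl] | CC(C)(C)[Si](c1ccccc1)(c1ccccc1)OC/C=C(\C)CC[C@H]1[C@](C)(CC[C@H](Br)C(C)(C)Cl)[C@@H]2CC[C@@]1(C)O2 | intermediate
15 | (E)-5-[(1R,2S,3S,4S)-3-((S)-3-bromo-4-chloro-4-methylpentyl)-1,3-dimethyl-7-oxabicyclo[2.2.1]heptan-2-yl]-3-methylpent-2-en-1-ol | OC/C=C(\C)CC[C@H]1[C@](C)(CC[C@H](Br)C(C)(C)Cl)[C@@H]2CC[C@@]1(C)O2 | intermediate
16 | (2S,3S)-epoxy alcohol of 15 | OC[C@@H]1O[C@@]1(C)CC[C@H]2[C@](C)(CC[C@H](Br)C(C)(C)Cl)[C@@H]3CC[C@@]2(C)O3 | intermediate
17 | (2R,3S)-epoxy aldehyde | O=C[C@@H]1O[C@@]1(C)CC[C@H]2[C@](C)(CC[C@H](Br)C(C)(C)Cl)[C@@H]3CC[C@@]2(C)O3 | intermediate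
18 | (S)-5-[(1R,2S,3S,4S)-3-((S)-3-bromo-4-chloro-4-methylpentyl)-1,3-dimethyl-7-oxabicyclo[2.2.1]heptan-2-yl]-3-methylpent-1-en-3-ol | C=C[C@@](C)(O)CC[C@H]1[C@](C)(CC[C@H](Br)C(C)(C)Cl)[C@@H]2CC[C@@]1(C)O2 | target

## Totals and risks

**Total steps:** 15. **Longest linear sequence:** 14 (3 → 4 → 5 → 6 → 8 → … → 18; the arm from 1 is 13).

**Three steps most likely to fail, each with a fallback that changes the approach:**

- **Step 5** (quaternary centre by alkylation with an unactivated homoallylic iodide; slow, with E2 and O-alkylation competing). Fallback: install the chain in stages through a reactive electrophile. Allylate the 6-methyl enolate (allyl bromide, or Tsuji Pd-allylation of the allyl enol carbonate), then 9-BBN hydroboration–oxidation, oxidation to the aldehyde and Ph3P=CMe2 olefination.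
- **Step 11** (tertiary chlorination through the bromonium ion; elimination or halide scrambling). Fallback: reverse the order of halogen introduction from the same epoxide 12. Open it with chloride at the tertiary carbon under Lewis acid (TiCl4-type), then put bromine on the secondary carbinol by invertive displacement (triflate, then LiBr), which gives the same (S)-bromide.
- **Step 15** (Wharton transposition; moderate yields with epoxy aldehydes, and hydrazine in the presence of alkyl halides). Fallback: move the transposition ahead of halogenation and make it reductive. From 11: desilylate, Sharpless epoxidation, epoxy iodide, Zn-mediated opening to the tertiary allylic alcohol, TES protection; then Shi epoxidation, Li2NiBr4, neutral chlorination (Ghosez reagent) and HF·pyridine.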